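The readings are simulated for an exercise; noise was put on by code.

The forecaster and the kineticist read the same two runs and differ on one question: how many nucleophile are spent for each electrophile that reacts?

| flask | electrophile | nucleophile | free base | remark | time |
|---|---|---|---|---|---|
| cedar | 0.50 M | 1.9 M | 0.40 M | run made earlier |  |
| maple | 0.25 M | 1.25 M | 0.40 M | run made earlier |  |
| Monday's | 0.50 M | 1.25 M | 0.600 M |  | 2.5 h |
| Saturday's | 0.50 M | 1.25 M | 0.400 M |  | 2.5 h |
| Tuesday's | 0.50 M | 1.25 M | 0.900 M |  | 2.5 h |

| run | time / min | electrophile / % | target / % |
|---|---|---|---|
| cedar | 12.0 | 73 | 26 |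
| cedar | 25.0 | 57 | 44 |
| cedar | 40.0 | 41 | 62 |
| cedar | 50.0 | 32 | 67 |
| cedar | 60.0 | 28 | 73 |
| cedar | 80.0 | 22 | 79 |
| cedar | 90.0 | 18 | 83 |
| maple | 12.0 | 79 | 19 |
| maple | 25.0 | 67 | 33 |
| maple | 40.0 | 51 | 48 |
| maple | 50.0 | 45 | 57 |
| maple | 60.0 | 39 | 60 |
| maple | 80.0 | 34 | 68 |
| maple | 90.0 | 24 | 71 |

(readings scatter by 1.5 percentage points)

* part of the electrophile that has reacted at the end, Monday's
* part of the electrophile that has reacted at the end, Saturday's
* part of the electrophile that has reacted at the end, Tuesday's
* what raising the concentration of free base from its lowest to its highest value here does to the part of the electrophile that has reacted (changes below 5 percentage points count as none) (it falls / it rises / no change)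

- no earlier run changes the charge of free base; that part of a forecast is a guess

Both take the rate as a constant times electrophile times free nucleophile. The forecaster holds the one-spend view, “Free base probably only scavenges the acid released”, so in that view one nucleophile goes per electrophile as long as free base takes the acid. The forecast gives Saturday's 84% (range 78% to 88%), Monday's 85%, Tuesday's 85%, and for the trend: no change.

The kineticist answers from the cedar run. Integrated with one spend, the second-order law gives 0.0143 M⁻¹ min⁻¹ from the reading at 12.0 min, but 0.0117 M⁻¹ min⁻¹ from the reading at 90.0 min. The later value is lower, though both carry the scatter. The kineticist's two-spend view makes the nucleophile its own acid scavenger, so free nucleophile falls by two for each electrophile reacted. The first reading then gives 0.0149 M⁻¹ min⁻¹. The two-spend rate constant, defined as the constant from cedar's last reading when each reacted electrophile removes two nucleophile, is 0.0142 M⁻¹ min⁻¹.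

Integrated over 2.5 h from Saturday's charges, this constant gives the kineticist's own figure of 77.9% reacted. Free base does not enter this sum, so the kineticist expects the same for Monday's and Tuesday's, and also no change. The two agree on the trend but differ on the level, and the kineticist's acid taker remains a guess, since no run varied the base.

The simulation gives Saturday's 78.4%, Monday's 78.5% and Tuesday's 78.8%, a change of 0.42 percentage points: no change.

    nucleophile + acid set free ⇌ protonated nucleophile, settled at all times (K = 180 M⁻¹)
    electrophile + nucleophile ⇌ acid set free + target (K = 0.850, k = 2.40 × 10⁻⁴ M⁻¹ s⁻¹)
    acid set free + free base ⇌ salt of the base (K = 1200 M⁻¹, k = 0.00300 M⁻¹ s⁻¹)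

At 2.50 h Saturday's holds more protonated nucleophile, 0.363 M, than salt of the base, 0.0244 M. The forecaster's picture fits another flask at another time: at 25.0 h in Tuesday's, salt of the base at 0.366 M exceeds protonated nucleophile at 0.132 M. For the neighbour of Saturday's charged with 0.31 M of nucleophile, other charges and time held, the two-spend rate constant reckons 25.7% reacted, and that flask gives 27.4%.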